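The eudesmane core is cut across C5–C10 and C1–C2, so that rings A and B come from one acyclic trienal. A Lewis acid promoted intramolecular Diels–Alder reaction of a 2-substituted acrolein (C10=C1) with an E-diene (C5=C4–C3=C2) closes both rings at once. It exploits the trans C5/C10 junction of rings A and B and leaves the C3=C4 alkene beside it for α-face oxygenation at C4, the ether carbon. The precursor carries the diene and the enal at the ends of the C6–C9 chain, whose C7 stereocentre is bought as (R)-α-terpineol. Angular formyl-to-methyl reduction, SNAr etherification, Suzuki coupling and benzylic vinylation complete the honokiol ether.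

Key step: step 8

Remark: eudesmane numbering is used for the terpenoid part (C4 ether carbon, C5 and C10 ring-fusion carbons, C7 side-chain carbon, C14 angular carbon), and 2-allyl-4-bromophenol is taken as a purchased compound.

Step 1
Reactants: 1 (R)-(+)-α-terpineol
Product: 2 triethyl({2-[(1R)-4-methylcyclohex-3-en-1-yl]propan-2-yl}oxy)silane
Conditions: Et3SiOTf, 2,6-lutidine, CH2Cl2, 0 °C
Reagents that add atoms: triethylsilyl trifluoromethanesulfonate, CC[Si](CC)(CC)OS(=O)(=O)C(F)(F)F
Why: Silylation of a tertiary alcohol with the silyl triflate and a hindered pyridine base is reliable where the chloride is too slow, and it masks the hydroxyl group against the enolate, Lewis acid and alkoxide chemistry ahead without touching the stereocentre.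

Step 2
Reactants: 2 triethyl({2-[(1R)-4-methylcyclohex-3-en-1-yl]propan-2-yl}oxy)silane
Product: 4 (3R)-6-oxo-3-[2-(triethylsilyloxy)propan-2-yl]heptanal, via ozonide 3 (not isolated)
Conditions: O3, CH2Cl2, −78 °C; then PPh3, −78 °C to rt
Reagents that add atoms: ozone, [O-][O+]=O
Why: Ozonolysis with reductive work-up cleaves the only alkene by cycloaddition, cycloreversion and recombination to the ozonide, which PPh3 reduces to the methyl ketone and the aldehyde, and the stereocentre, β to the new aldehyde, cannot epimerise.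

Step 3
Reactants: 4 (3R)-6-oxo-3-[2-(triethylsilyloxy)propan-2-yl]heptanal; 5 2-(triphenylphosphoranylidene)propanal
Product: 6 (2E,5R)-2-methyl-8-oxo-5-[2-(triethylsilyloxy)propan-2-yl]non-2-enal
Conditions: toluene, 80 °C
Reagents that add atoms: none
Why: In this Wittig reaction the stabilised formyl ylide reacts with the aldehyde and not with the ketone and gives the E-configured 2-methyl-2-enal through reversible oxaphosphetane formation.

Step 4
Reactants: 6 (2E,5R)-2-methyl-8-oxo-5-[2-(triethylsilyloxy)propan-2-yl]non-2-enal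
Product: 7 (5R,7E)-8-methyl-5-[2-(triethylsilyloxy)propan-2-yl]deca-7,9-dien-2-one
Conditions: Ph3PCH3Br, KN(SiMe3)2, THF, 0 °C; ylide (1 equiv) added to 6 at −78 °C, then to 0 °C
Reagents that add atoms: methyltriphenylphosphonium bromide, C[P+](c1ccccc1)(c1ccccc1)c1ccccc1.[Br-]
Why: Wittig methylenation with one equivalent of the unstabilised ylide at low temperature takes the conjugated aldehyde ahead of the saturated methyl ketone and turns the enal into the terminal diene with the E geometry of the trisubstituted alkene unchanged.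

Step 5
Reactants: 7 (5R,7E)-8-methyl-5-[2-(triethylsilyloxy)propan-2-yl]deca-7,9-dien-2-one
Product: 9 (5R,7E)-8-methyl-5-[2-(triethylsilyloxy)propan-2-yl]deca-1,7,9-trien-2-yl trifluoromethanesulfonate, via lithium enolate 8 (not isolated)
Conditions: LiN(iPr)2, THF, −78 °C; then N-(5-chloropyridin-2-yl)bis(trifluoromethanesulfonimide), −78 to −20 °C
Reagents that add atoms: N-(5-chloropyridin-2-yl)bis(trifluoromethanesulfonimide), O=S(=O)(N(c1ccc(Cl)cn1)S(=O)(=O)C(F)(F)F)C(F)(F)F
Why: Kinetic enolisation with the hindered lithium amide at −78 °C removes a proton from the methyl group, and O-sulfonylation of this less substituted enolate by the reactive pyridyl triflimide at the same temperature gives the 1,1-disubstituted enol triflate before the enolate can equilibrate (kinetic enol triflate formation).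

Step 6
Reactants: 9 (5R,7E)-8-methyl-5-[2-(triethylsilyloxy)propan-2-yl]deca-1,7,9-trien-2-yl trifluoromethanesulfonate
Product: 10 (5R,7E)-N-methoxy-N,8-dimethyl-2-methylidene-5-[2-(triethylsilyloxy)propan-2-yl]deca-7,9-dienamide
Conditions: Pd(OAc)2 (cat.), PPh3, CO (1 atm), MeNHOMe·HCl, Et3N, DMF, rt
Reagents that add atoms: carbon monoxide, [C-]#[O+]; N,O-dimethylhydroxylamine hydrochloride, CNOC.Cl
Why: Palladium-catalysed aminocarbonylation of an enol triflate (oxidative addition, CO insertion, acyl transfer to the amine) gives the 2-substituted acrylamide, and CO insertion at room temperature is expected to outrun Heck-type addition of the vinylpalladium species to the tethered diene.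

Step 7
Reactants: 10 (5R,7E)-N-methoxy-N,8-dimethyl-2-methylidene-5-[2-(triethylsilyloxy)propan-2-yl]deca-7,9-dienamide
Product: 11 (5R,7E)-8-methyl-2-methylidene-5-[2-(triethylsilyloxy)propan-2-yl]deca-7,9-dienal
Conditions: iBu2AlH, THF, −78 °C; aq. potassium sodium tartrate
Reagents that add atoms: none
Why: Reduction of an N-methoxy-N-methylamide stops at the chelated tetrahedral aluminium adduct, which gives the aldehyde only on aqueous work-up, so the 2-substituted acrolein forms without over-reduction or conjugate reduction (Weinreb amide reduction).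

Step 8
Reactants: 11 (5R,7E)-8-methyl-2-methylidene-5-[2-(triethylsilyloxy)propan-2-yl]deca-7,9-dienal
Product: 12 11-(triethylsilyloxy)eudesm-3-en-14-al, that is (2R,4aS,8aS)-8-methyl-2-[2-(triethylsilyloxy)propan-2-yl]-1,3,4,5,6,8a-hexahydronaphthalene-4a(2H)-carbaldehyde
Conditions: Me2AlCl, CH2Cl2, −78 to −20 °C
Reagents that add atoms: none
Why: Me2AlCl binds the formyl oxygen and lowers the LUMO of the 2-substituted acrolein, which then adds to the tethered diene in a concerted but asynchronous [4+2] cycloaddition in which the C1–C2 bond forms ahead of the C5–C10 bond. The closest known reaction type is the Lewis acid promoted type 1 intramolecular Diels–Alder reaction of 1,7,9-decatrienes that carry a 2-substituted acrolein as dienophile. Ring A closes as the new cyclohexene of the cycloaddition (C1, C2, C3, C4, C5, C10), and ring B closes in the fused mode at the same moment, because the C6–C9 tether already links the diene terminus C5 to the dienophile carbon C10. C10 and C5 are set relative to each other by the endo position of the complexed formyl group: the tether is then exo, so C6, the outside substituent of the E-diene terminus, ends cis to the formyl carbon and H5 trans to it, which is the trans ring fusion with an axial formyl group. Their absolute configuration is relayed from C7, whose bulky silyloxypropyl group takes an equatorial place in the chair-like array of the forming ring B and so exposes one diene face only, ending cis to the formyl group. The step thus needs endo (formyl) and diene face selectivity, secured by the aluminium–aldehyde complex and by the purchased C7 centre, while regiochemistry is fixed by the tether and the new C3=C4 alkene lies ready for step 11.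

Step 9
Reactants: 12 11-(triethylsilyloxy)eudesm-3-en-14-al
Product: 13 11-(triethylsilyloxy)eudesm-3-en-14-al (E)-tosylhydrazone
Conditions: TsNHNH2, EtOH, 50 °C
Reagents that add atoms: 4-methylbenzenesulfonohydrazide, Cc1ccc(cc1)S(=O)(=O)NN
Why: Condensation of the aldehyde with tosylhydrazide (hydrazone formation) is feasible even at the neopentyl position because the formyl carbon itself is unhindered, and the quaternary C10 rules out epimerisation or enolisation.

Step 10
Reactants: 13 11-(triethylsilyloxy)eudesm-3-en-14-al (E)-tosylhydrazone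
Product: 15 11-(triethylsilyloxy)eudesm-3-ene, via N-boryl tosylhydrazine 14 (not isolated)
Conditions: catecholborane, CHCl3, 0 °C to rt; then NaOAc·3H2O, 60 °C
Reagents that add atoms: none
Why: In this tosylhydrazone reduction the borane delivers hydride to the C=N carbon, acetate then triggers loss of sulfinate to the alkyl diazene, which releases N2 and leaves the C14 methyl group, and the quaternary C10 excludes alkene-forming elimination while the conditions spare the silyl ether and the C3=C4 alkene.

Step 11
Reactants: 15 11-(triethylsilyloxy)eudesm-3-ene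
Product: 16 3α,4α-epoxy-11-(triethylsilyloxy)eudesmane
Conditions: mCPBA, NaHCO3, CH2Cl2, 0 °C
Reagents that add atoms: 3-chloroperoxybenzoic acid, O=C(OO)c1cccc(Cl)c1
Why: Peracid epoxidation (Prilezhaev reaction) of the trisubstituted C3=C4 alkene should occur on the α face because the axial 10β-methyl group shields the β face, which places the C4–O bond α.

Step 12
Reactants: 16 3α,4α-epoxy-11-(triethylsilyloxy)eudesmane
Product: 17 11-(triethylsilyloxy)eudesman-4α-ol
Conditions: LiEt3BH, THF, 0 to 60 °C; then H2O
Reagents that add atoms: none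
Why: The strongly nucleophilic hydride opens the trisubstituted epoxide by SN2 attack at the secondary C3 anti to oxygen (epoxide reduction), so the C4–O bond set in step 11 is kept and the tertiary 4α-alcohol with a 4β-methyl group results.

Step 13
Reactants: 17 11-(triethylsilyloxy)eudesman-4α-ol; 18 3-bromo-4-fluorobenzonitrile
Product: 20 3-bromo-4-{[11-(triethylsilyloxy)eudesman-4α-yl]oxy}benzonitrile, via potassium alkoxide 19 (not isolated)
Conditions: KN(SiMe3)2, THF, 0 °C; then 18, THF/DMF, rt to 50 °C
Reagents that add atoms: none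
Why: Nucleophilic aromatic substitution by addition–elimination through a Meisenheimer adduct is activated by the para cyano group and the ortho bromine, fluoride is the best leaving group for it, and the C4–O bond is not broken so the configuration at C4 is retained.

Step 14
Reactants: 21 2-allyl-4-bromophenol
Product: 22 (2-allyl-4-bromophenoxy)triisopropylsilane
Conditions: iPr3SiCl, imidazole, DMF, rt
Reagents that add atoms: chlorotriisopropylsilane, CC(C)[Si](Cl)(C(C)C)C(C)C
Why: Silylation of the phenol with the silyl chloride and imidazole is routine and gives an aryl silyl ether that withstands the aqueous base of the cross-coupling and the hydride reagents used later.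

Step 15
Reactants: 22 (2-allyl-4-bromophenoxy)triisopropylsilane
Product: 23 [2-allyl-4-(4,4,5,5-tetramethyl-1,3,2-dioxaborolan-2-yl)phenoxy]triisopropylsilane
Conditions: B2pin2, PdCl2(dppf) (cat.), KOAc, 1,4-dioxane, 85 °C
Reagents that add atoms: bis(pinacolato)diboron, CC1(C)OB(OC1(C)C)B1OC(C)(C)C(C)(C)O1
Why: Miyaura borylation of the aryl bromide with the diboron reagent under weak acetate base gives the pinacol boronate and tolerates the silyl ether and the allyl group.

Step 16
Reactants: 20 3-bromo-4-{[11-(triethylsilyloxy)eudesman-4α-yl]oxy}benzonitrile; 23 [2-allyl-4-(4,4,5,5-tetramethyl-1,3,2-dioxaborolan-2-yl)phenoxy]triisopropylsilane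
Product: 24 3'-allyl-6-{[11-(triethylsilyloxy)eudesman-4α-yl]oxy}-4'-(triisopropylsilyloxy)biphenyl-3-carbonitrile
Conditions: Pd(OAc)2 (cat.), SPhos, K3PO4, toluene/H2O, 80 °C
Reagents that add atoms: none
Why: Suzuki–Miyaura coupling with a bulky electron-rich biarylphosphine ligand lets oxidative addition and reductive elimination proceed at the bromide flanked by the tertiary alkoxy group, and the nitrile, both silyl ethers and the allyl group are inert to it.

Step 17
Reactants: 24 3'-allyl-6-{[11-(triethylsilyloxy)eudesman-4α-yl]oxy}-4'-(triisopropylsilyloxy)biphenyl-3-carbonitrile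
Product: 26 (3'-allyl-6-{[11-(triethylsilyloxy)eudesman-4α-yl]oxy}-4'-(triisopropylsilyloxy)biphenyl-3-yl)methanol, via biaryl aldehyde 25 (not isolated)
Conditions: iBu2AlH, toluene, −78 to 0 °C; MeOH then aq. potassium sodium tartrate, rt; then NaBH4, 0 °C
Reagents that add atoms: water, O
Why: Partial hydride reduction of the nitrile to the N-aluminio imine, hydrolysis to the aldehyde and borohydride reduction (nitrile-to-aldehyde reduction followed by carbonyl reduction) give the benzylic alcohol without acid, so the tertiary alkyl aryl ether and the silyl ethers survive.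

Step 18
Reactants: 26 (3'-allyl-6-{[11-(triethylsilyloxy)eudesman-4α-yl]oxy}-4'-(triisopropylsilyloxy)biphenyl-3-yl)methanol
Product: 27 3'-allyl-5-(bromomethyl)-2-{[11-(triethylsilyloxy)eudesman-4α-yl]oxy}-4'-(triisopropylsilyloxy)biphenyl
Conditions: CBr4, PPh3, CH2Cl2, 0 °C; used at once
Reagents that add atoms: carbon tetrabromide, BrC(Br)(Br)Br
Why: The Appel reaction converts the benzylic alcohol into the bromide under neutral conditions that avoid HBr, which would cleave the tertiary alkyl aryl ether.

Step 19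
Reactants: 27 3'-allyl-5-(bromomethyl)-2-{[11-(triethylsilyloxy)eudesman-4α-yl]oxy}-4'-(triisopropylsilyloxy)biphenyl
Product: 28 3',5-diallyl-2-{[11-(triethylsilyloxy)eudesman-4α-yl]oxy}-4'-(triisopropylsilyloxy)biphenyl
Conditions: Bu3SnCH=CH2, Pd(PPh3)4 (cat.), toluene, 80 °C
Reagents that add atoms: tributyl(vinyl)stannane, C=C[Sn](CCCC)(CCCC)CCCC
Why: Stille coupling of a benzylic bromide with a vinylstannane forms the ArCH2–CH=CH2 bond under neutral conditions, so no base is present that could move the new alkene into conjugation with the ring.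

Step 20
Reactants: 28 3',5-diallyl-2-{[11-(triethylsilyloxy)eudesman-4α-yl]oxy}-4'-(triisopropylsilyloxy)biphenyl
Product: 29 3',5-diallyl-2-{[(1R,4aR,7R,8aR)-7-(2-hydroxypropan-2-yl)-1,4a-dimethyldecahydronaphthalen-1-yl]oxy}biphenyl-4'-ol
Conditions: Bu4NF, THF, rt to 45 °C
Reagents that add atoms: none
Why: Fluoride-induced desilylation cleaves both the aryl triisopropylsilyl ether and the tertiary triethylsilyl ether through pentacoordinate silicon under non-acidic conditions, which keeps the acid-labile tertiary alkyl aryl ether and both allyl groups intact.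

Compound list

1 | (R)-(+)-α-terpineol, 2-[(1R)-4-methylcyclohex-3-en-1-yl]propan-2-ol | CC1=CC[C@H](C(C)(C)O)CC1 | starting material
2 | triethyl({2-[(1R)-4-methylcyclohex-3-en-1-yl]propan-2-yl}oxy)silane | CC1=CC[C@H](C(C)(C)O[Si](CC)(CC)CC)CC1 | intermediate
3 | ozonide of 2 (formed in situ), 1-methyl-4-[2-(triethylsilyloxy)propan-2-yl]-7,8,9-trioxabicyclo[4.2.1]nonane, side-chain centre as in 2, mixture at the two bridgeheads | CC12CC[C@@H](C(C)(C)O[Si](CC)(CC)CC)CC(OO1)O2 | intermediate
4 | (3R)-6-oxo-3-[2-(triethylsilyloxy)propan-2-yl]heptanal | O=CC[C@H](C(C)(C)O[Si](CC)(CC)CC)CCC(C)=O | intermediate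
5 | 2-(triphenylphosphoranylidene)propanal | CC(C=O)=P(c1ccccc1)(c1ccccc1)c1ccccc1 | starting material
6 | (2E,5R)-2-methyl-8-oxo-5-[2-(triethylsilyloxy)propan-2-yl]non-2-enal | O=C/C(C)=C/C[C@H](C(C)(C)O[Si](CC)(CC)CC)CCC(C)=O | intermediate
7 | (5R,7E)-8-methyl-5-[2-(triethylsilyloxy)propan-2-yl]deca-7,9-dien-2-one | C=C/C(C)=C/C[C@H](C(C)(C)O[Si](CC)(CC)CC)CCC(C)=O | intermediate
8 | lithium (5R,7E)-8-methyl-5-[2-(triethylsilyloxy)propan-2-yl]deca-1,7,9-trien-2-olate (formed in situ) | [Li+].C=C([O-])CC[C@@H](C(C)(C)O[Si](CC)(CC)CC)C/C=C(\C)C=C | intermediate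
9 | (5R,7E)-8-methyl-5-[2-(triethylsilyloxy)propan-2-yl]deca-1,7,9-trien-2-yl trifluoromethanesulfonate | C=C(OS(=O)(=O)C(F)(F)F)CC[C@@H](C(C)(C)O[Si](CC)(CC)CC)C/C=C(\C)C=C | intermediate
10 | (5R,7E)-N-methoxy-N,8-dimethyl-2-methylidene-5-[2-(triethylsilyloxy)propan-2-yl]deca-7,9-dienamide | C=C(C(=O)N(C)OC)CC[C@@H](C(C)(C)O[Si](CC)(CC)CC)C/C=C(\C)C=C | intermediate
11 | (5R,7E)-8-methyl-2-methylidene-5-[2-(triethylsilyloxy)propan-2-yl]deca-7,9-dienal (trienal, precursor of the key step) | C=C(C=O)CC[C@@H](C(C)(C)O[Si](CC)(CC)CC)C/C=C(\C)C=C | intermediate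
12 | 11-(triethylsilyloxy)eudesm-3-en-14-al (5α-H, 7β side chain, 10β-formyl), (2R,4aS,8aS)-8-methyl-2-[2-(triethylsilyloxy)propan-2-yl]-1,3,4,5,6,8a-hexahydronaphthalene-4a(2H)-carbaldehyde | CC1=CCC[C@]2(C=O)CC[C@@H](C(C)(C)O[Si](CC)(CC)CC)C[C@H]21 | intermediate
13 | (E)-tosylhydrazone of 12, ring stereocentres as in 12 | CC1=CCC[C@]2(/C=N/NS(=O)(=O)c3ccc(C)cc3)CC[C@@H](C(C)(C)O[Si](CC)(CC)CC)C[C@H]21 | intermediate
14 | N-(1,3,2-benzodioxaborol-2-yl)-N-[11-(triethylsilyloxy)eudesm-3-en-14-yl]-N'-tosylhydrazine (formed in situ) | CC1=CCC[C@]2(CN(B3Oc4ccccc4O3)NS(=O)(=O)c3ccc(C)cc3)CC[C@@H](C(C)(C)O[Si](CC)(CC)CC)C[C@H]21 | intermediate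
15 | 11-(triethylsilyloxy)eudesm-3-ene (α-eudesmol triethylsilyl ether), (2R,4aR,8aR)-4a,8-dimethyl-2-[2-(triethylsilyloxy)propan-2-yl]-1,2,3,4,4a,5,6,8a-octahydronaphthalene | CC1=CCC[C@]2(C)CC[C@@H](C(C)(C)O[Si](CC)(CC)CC)C[C@H]21 | intermediate
16 | 3α,4α-epoxy-11-(triethylsilyloxy)eudesmane (5α-H, 7β side chain, 10β-methyl) | C[C@@]12O[C@@H]1CC[C@]3(C)CC[C@@H](C(C)(C)O[Si](CC)(CC)CC)C[C@H]32 | intermediate
17 | 11-(triethylsilyloxy)eudesman-4α-ol, (1R,4aR,7R,8aR)-1,4a-dimethyl-7-[2-(triethylsilyloxy)propan-2-yl]decahydronaphthalen-1-ol | O[C@]1(C)CCC[C@]2(C)CC[C@@H](C(C)(C)O[Si](CC)(CC)CC)C[C@H]21 | intermediate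
18 | 3-bromo-4-fluorobenzonitrile | N#Cc1ccc(F)c(Br)c1 | starting material
19 | potassium alkoxide of 17 (formed in situ) | [K+].[O-][C@]1(C)CCC[C@]2(C)CC[C@@H](C(C)(C)O[Si](CC)(CC)CC)C[C@H]21 | intermediate
20 | 3-bromo-4-{[(1R,4aR,7R,8aR)-1,4a-dimethyl-7-[2-(triethylsilyloxy)propan-2-yl]decahydronaphthalen-1-yl]oxy}benzonitrile | N#Cc1ccc(O[C@]2(C)CCC[C@]3(C)CC[C@@H](C(C)(C)O[Si](CC)(CC)CC)C[C@H]32)c(Br)c1 | intermediate
21 | 2-allyl-4-bromophenol | C=CCc1cc(Br)ccc1O | starting material
22 | (2-allyl-4-bromophenoxy)triisopropylsilane | C=CCc1cc(Br)ccc1O[Si](C(C)C)(C(C)C)C(C)C | intermediate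
23 | [2-allyl-4-(4,4,5,5-tetramethyl-1,3,2-dioxaborolan-2-yl)phenoxy]triisopropylsilane | C=CCc1cc(B2OC(C)(C)C(C)(C)O2)ccc1O[Si](C(C)C)(C(C)C)C(C)C | intermediate
24 | 3'-allyl-6-{[11-(triethylsilyloxy)eudesman-4α-yl]oxy}-4'-(triisopropylsilyloxy)biphenyl-3-carbonitrile | N#Cc1ccc(O[C@]2(C)CCC[C@]3(C)CC[C@@H](C(C)(C)O[Si](CC)(CC)CC)C[C@H]32)c(-c2ccc(O[Si](C(C)C)(C(C)C)C(C)C)c(CC=C)c2)c1 | intermediate
25 | 3'-allyl-6-{[11-(triethylsilyloxy)eudesman-4α-yl]oxy}-4'-(triisopropylsilyloxy)biphenyl-3-carbaldehyde (formed in situ) | O=Cc1ccc(O[C@]2(C)CCC[C@]3(C)CC[C@@H](C(C)(C)O[Si](CC)(CC)CC)C[C@H]32)c(-c2ccc(O[Si](C(C)C)(C(C)C)C(C)C)c(CC=C)c2)c1 | intermediate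
26 | (3'-allyl-6-{[11-(triethylsilyloxy)eudesman-4α-yl]oxy}-4'-(triisopropylsilyloxy)biphenyl-3-yl)methanol | OCc1ccc(O[C@]2(C)CCC[C@]3(C)CC[C@@H](C(C)(C)O[Si](CC)(CC)CC)C[C@H]32)c(-c2ccc(O[Si](C(C)C)(C(C)C)C(C)C)c(CC=C)c2)c1 | intermediate
27 | 3'-allyl-5-(bromomethyl)-2-{[11-(triethylsilyloxy)eudesman-4α-yl]oxy}-4'-(triisopropylsilyloxy)biphenyl | BrCc1ccc(O[C@]2(C)CCC[C@]3(C)CC[C@@H](C(C)(C)O[Si](CC)(CC)CC)C[C@H]32)c(-c2ccc(O[Si](C(C)C)(C(C)C)C(C)C)c(CC=C)c2)c1 | intermediate
28 | 3',5-diallyl-2-{[11-(triethylsilyloxy)eudesman-4α-yl]oxy}-4'-(triisopropylsilyloxy)biphenyl | C=CCc1ccc(O[C@]2(C)CCC[C@]3(C)CC[C@@H](C(C)(C)O[Si](CC)(CC)CC)C[C@H]32)c(-c2ccc(O[Si](C(C)C)(C(C)C)C(C)C)c(CC=C)c2)c1 | intermediate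
29 | CNP0219722.1, 3',5-diallyl-2-{[(1R,4aR,7R,8aR)-7-(2-hydroxypropan-2-yl)-1,4a-dimethyldecahydronaphthalen-1-yl]oxy}biphenyl-4'-ol (4α-O-aryl, 5α-H, 7β side chain, 10β-methyl) | C=CCc1ccc(O[C@]2(C)CCC[C@]3(C)CC[C@@H](C(C)(C)O)C[C@H]32)c(-c2ccc(O)c(CC=C)c2)c1 | target

Total step count: 20. Longest linear sequence: 18 steps (steps 1 to 13 and 16 to 20, from 1 to 29).

Steps most likely to fail

Step 8. The Lewis acid may erode the endo (formyl) preference, or it may trigger oligomerisation of the diene or ionisation of the tertiary silyl ether faster than the cycloaddition. The fallback changes the dienophile and drops the Lewis acid. It sets out from enol triflate 9: methoxycarbonylation (Pd(OAc)2, PPh3, CO, MeOH, Et3N, DMF, rt) gives the acrylate methyl (5R,7E)-8-methyl-2-methylidene-5-[2-(triethylsilyloxy)propan-2-yl]deca-7,9-dienoate F1. Heating F1 in toluene (170 °C, sealed vessel, BHT) brings about the thermal intramolecular Diels–Alder reaction through the same chair-like tether and gives the angular ester methyl 11-(triethylsilyloxy)eudesm-3-en-14-oate F2, from which any cis-fused isomer is separated. LiAlH4 reduction then gives the neopentyl alcohol 11-(triethylsilyloxy)eudesm-3-en-14-ol F3, and Dess–Martin oxidation brings the material back to aldehyde 12.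

Step 13. Addition of the hindered tertiary alkoxide to the fluoroarene may be slow, so that base-induced attack on the nitrile or decomposition of the electrophile wins. The fallback replaces addition–elimination by ligand coupling at iodine. It sets out from alcohol 17, whose alkoxide (NaH or KN(SiMe3)2, toluene, rt) is arylated with the diaryliodonium salt (2-bromo-4-cyanophenyl)(2,4,6-trimethoxyphenyl)iodonium 4-methylbenzenesulfonate F4. This salt is made separately from 3-bromo-4-iodobenzonitrile, mCPBA, TsOH·H2O and 1,3,5-trimethoxybenzene. The electron-poor, ortho-substituted aryl group is the one transferred, and the route is rejoined at aryl ether 20.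

Step 10. Hydride transfer to the hindered neopentyl hydrazone may stay incomplete, or the diazene may decompose by paths other than clean loss of N2. The fallback is the Wolff–Kishner reduction in its Huang-Minlon form. It sets out from aldehyde 12 (N2H4·H2O, KOH, diethylene glycol, 130 then 200 °C); the hot alkali is expected to remove the silyl group as well and to give α-eudesmol F5. Resilylation (Et3SiOTf, 2,6-lutidine, CH2Cl2) returns to 15.

Further compounds

F1 | step 8 | methyl (5R,7E)-8-methyl-2-methylidene-5-[2-(triethylsilyloxy)propan-2-yl]deca-7,9-dienoate | C=C(C(=O)OC)CC[C@@H](C(C)(C)O[Si](CC)(CC)CC)C/C=C(\C)C=C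
F2 | step 8 | methyl 11-(triethylsilyloxy)eudesm-3-en-14-oate | CC1=CCC[C@]2(C(=O)OC)CC[C@@H](C(C)(C)O[Si](CC)(CC)CC)C[C@H]21
F3 | step 8 | 11-(triethylsilyloxy)eudesm-3-en-14-ol | CC1=CCC[C@]2(CO)CC[C@@H](C(C)(C)O[Si](CC)(CC)CC)C[C@H]21
F4 | step 13 | (2-bromo-4-cyanophenyl)(2,4,6-trimethoxyphenyl)iodonium 4-methylbenzenesulfonate | N#Cc1ccc([I+]c2c(OC)cc(OC)cc2OC)c(Br)c1.Cc1ccc(S(=O)(=O)[O-])cc1
F5 | step 10 | α-eudesmol, 2-[(2R,4aR,8aR)-4a,8-dimethyl-1,2,3,4,4a,5,6,8a-octahydronaphthalen-2-yl]propan-2-ol | CC1=CCC[C@]2(C)CC[C@@H](C(C)(C)O)C[C@H]21
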